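(The constants used here are those of an exercise; the rest is arithmetic.)

I began from the leftover, the free starting material still in the flask at work-up, and from what its size beside the target could tell me.

    starting material + enzyme ⇌ starting complex (K1 = 1300 M⁻¹, k1 = 1.5 × 10⁷ M⁻¹ s⁻¹)
    second substrate + starting complex ⇌ ternary complex (K2 = 1.2 × 10⁵ M⁻¹, k2 = 4.8 × 10⁷ M⁻¹ s⁻¹)
    starting material + protic impurity → quenched substrate (k3 = 1000 M⁻¹ s⁻¹)
    2 starting material → self-condensation product (k4 = 350 M⁻¹ s⁻¹)
    ternary complex ⇌ enzyme + target (K5 = 1.2 × 10⁻⁴ M, k5 = 580 s⁻¹)

| flask | starting material | second substrate | protic impurity | enzyme | time | remark |
|---|---|---|---|---|---|---|
| north | 0.20 mM | 0.240 mM | 0.0600 mM | 0.040 µM | 40 s | everything together in a closed stirred flask, run for 40 s |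
| north-west | 0.20 mM | 0.240 mM (fed, over 40.0 s) | 0.0600 mM | 0.040 µM | 40 s | a stirred flask in which second substrate is dosed at a steady rate over 40.0 s without added volume, worked up at 40 s |
| north-east | 0.20 mM (fed, over 40.0 s) | 0.240 mM | 0.0600 mM | 0.040 µM | 40 s | a stirred flask in which starting material is dosed at a steady rate over 40.0 s without added volume, worked up at 40 s |
| east | 0.20 mM | 0.240 mM | 0.0600 mM | 0.040 µM |  | a single well-mixed tank run continuously and read at steady state, 40 s in it on average |

- a species is counted by the starting material in it: one self-condensation product counts as two
- a doubled species enters its step squared and goes two at a time
- the stated concentrations are those of everything mixed, before any reaction; amounts are the same in each set-up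
- the feed brings no volume worth counting
- run time (north): 40 s

- order of the set-ups by the amount of target at the outlet or at the end, in percent of the starting material put in, highest first (north / north-west / north-east / east)
- amount of target at the outlet or at the end, in percent of the starting material put in, north
- amount of target at the outlet or at the end, in percent of the starting material put in, north-west
- amount of target at the outlet or at the end, in percent of the starting material put in, north-east
- amount of target at the outlet or at the end, in percent of the starting material put in, east

- I multiplied the equilibrium constants of the three reversible steps by the second substrate present, which gave 4.49 at the charge; this balance number is the ratio of target to free starting material at which the enzyme passes nothing net.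
- Below that ratio the enzyme makes target, and above it target goes back to starting material.
- At balance, 18.2 % of the pool of target plus free starting material stood free, so I treated that part as the small one and the two losses as a correction drawing on it.
- One number was not enough. In north at the start, self-condensation took 0.0280 mM s⁻¹ and quenching 0.0120 mM s⁻¹, while the enzyme's ceiling, with every enzyme held as ternary complex, was 0.0232 mM s⁻¹.
- Those losses together ran faster than that ceiling, so the balance number gave me a ratio but not the size of the pool, and I committed to no yield.
- I did commit to the bottom of the order: north-west held the whole charge of starting material while second substrate began from nothing, so I put it last.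
- The forecast gave north-east > east > north > north-west, with 31.5 % for north, 15.5 % for north-west, 42.5 % for north-east and 36 % for east. Its ground was this: “Keeping starting material low starves the second-order self-condensation”.
- The flask gave north-east > east > north > north-west, with 32.0 % for north, 18.3 % for north-west, 41.8 % for north-east and 36.2 % for east, each within the forecast's margin.
- North-east's 41.8 % belongs to one moment: left until 400 s, it read 18.8 %. At 40.0 s, its target to free starting material read 1.76, lower than the 2.93 that the balance number gave on the second substrate left, so by the rule the enzyme was still making target at work-up.
- For north-west with 0.96 mM of second substrate, the balance number came to 18.0 at the charge and 16.7 on the second substrate left. That run gave 34.4 % of target beside 2.2 % of free starting material, a ratio of 15.9.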